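The route rests on disconnecting the bond between C4, the oxygen-bearing quaternary carbon, and C5, the neighbouring methine, which is common to the dihydropyran and the nine-membered carbocycle. The key step exploits that C4 is a masked methyl ketone and C5 the γ-terminus of a dienol of the triketone ring. One vinylogous Mukaiyama aldol cyclization with hydride quench closes the nine-membered ring, sets C4 and C5 and leaves the linking CH2 (C7'). Its precursor is a seco-caryophyllane: the keto aldehyde from ozonolysis of (−)-β-caryophyllene, joined by Wittig olefination to the dearomatized (S)-2-methylbutanoylphloroglucinol. Cyclodehydration then closes the pyran.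

Key step: step 6

Remark: the triketone ring is drawn throughout as one enol tautomer; labels follow caryophyllane numbering (C1 and C9 cyclobutane ring fusion, C4, C5, C8 methylidene carbon), C7' is the CH2 between C5 and the triketone ring, whose carbons are C1' (CMe2), C2' (enol-ether carbon), C3' (bears C7'), C4' (enol), C5' (bears the acyl group) and C6' (ketone).

Step 1
Reactants: 1 (−)-β-caryophyllene
Product: 3 keto aldehyde 4-[(1S,2R)-3,3-dimethyl-2-(3-oxobutyl)cyclobutyl]pent-4-enal, via secondary ozonide 2 (not isolated)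
Conditions: O3 (1.0 equiv), CH2Cl2, −78 °C; then Me2S, −78 °C → rt
Reagents that add atoms: ozone, O=[O+][O-]
Why: Ozonolysis with one equivalent should cleave only the strained, trisubstituted endocyclic (E)-alkene, which reacts with ozone far faster than the 1,1-disubstituted methylidene, and C1 and C9 are not touched.

Step 2
Reactants: 4 phloroglucinol; 5 (S)-2-methylbutanoyl chloride
Product: 6 (S)-2-methyl-1-(2,4,6-trihydroxyphenyl)butan-1-one
Conditions: AlCl3 (3.5 equiv), CH2Cl2/PhNO2, 0 °C → rt; aq. HCl
Reagents that add atoms: none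
Why: Friedel–Crafts C-acylation of the symmetric, strongly activated triol can give only one ketone, and the low temperature is chosen to keep the α-stereocenter brought in with 5 from enolizing.

Step 3
Reactants: 6 (S)-2-methyl-1-(2,4,6-trihydroxyphenyl)butan-1-one
Product: 8 gem-dimethyl triketone 3,5-dihydroxy-6,6-dimethyl-2-[(2S)-2-methylbutanoyl]cyclohexa-2,4-dien-1-one, via C-monomethyl triol 7 (not isolated)
Conditions: NaOMe (3 equiv), MeI (2.1 equiv), MeOH, 0 °C → rt; aq. HCl
Reagents that add atoms: iodomethane, CI
Why: Double C-methylation of the phloroglucinate should go to the gem-dimethyl, dearomatized triketone because the first methyl group raises the nucleophilicity of its own ring carbon, and the polyanion is not enolized at the side-chain stereocenter by methoxide.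

Step 4
Reactants: 8 gem-dimethyl triketone
Product: 10 zwitterionic phosphonium salt (8 carrying CH2–PPh3+ on C3' as its enolate), via o-quinone methide 9 (not isolated)
Conditions: (CH2O)n, PPh3, NaOAc (cat.), AcOH/CH2Cl2, 40 °C
Reagents that add atoms: formaldehyde (as paraformaldehyde), C=O; triphenylphosphine, c1ccc(cc1)P(c1ccccc1)c1ccccc1
Why: Knoevenagel condensation with formaldehyde should give the o-quinone methide 9, which the soft phosphine, used in excess, traps by phospha-Michael addition before a second triketone can add, leaving a stable inner salt.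

Step 5
Reactants: 10 zwitterionic phosphonium salt; 3 keto aldehyde
Product: 13 (E)-dienol ketone (8 carrying the (1E)-5-[(1S,2R)-3,3-dimethyl-2-(3-oxobutyl)cyclobutyl]hexa-1,5-dien-1-yl chain on C3'), via dilithium ylide 11 (not isolated), via (Z)-dienol ketone 12 (not isolated)
Conditions: LiN(SiMe3)2 (2.1 equiv), THF, −78 → 0 °C; then 3, −78 °C → rt; aq. NH4Cl; then PhSSPh (10 mol %), blue light, benzene, rt
Reagents that add atoms: none
Why: Wittig olefination should take place at the aldehyde of 3 much faster than at its methyl ketone, and reversible thiyl-radical addition then equilibrates the (Z)-alkene formed alongside to the more stable (E)-dienol needed for step 6; no stereocenter is created.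

Step 6
Reactants: 13 (E)-dienol ketone
Product: 17 hydroxy triketone (8 carrying the [(1R,4R,5S,9S)-4-hydroxy-4,11,11-trimethyl-8-methylidenebicyclo[7.2.0]undecan-5-yl]methyl group on C3'), via bis(trimethylsilyl) dienol ether 14 (not isolated), via cyclized alkylidene triketone 15 (not isolated), via triethylsilyl enol ether 16 (not isolated)
Conditions: HN(SiMe3)2, CH2Cl2, 40 °C, then evaporation; Tf2NH (10 mol %), CH2Cl2 (0.002 M), −78 → −30 °C; then Et3SiH (3 equiv), −78 → 0 °C; then 1 M HCl, THF, 0 °C
Reagents that add atoms: none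
Why: Me3SiNTf2, formed in the flask from Tf2NH and 14, activates the C4 ketone, the γ-carbon C5 of the silyl dienol ether attacks it (intramolecular vinylogous Mukaiyama aldol reaction) with silyl transfer to the new alkoxide, and the alkylidene triketone 15 so formed (an o-quinone methide) takes hydride from Et3SiH at C7' before the silyl groups are hydrolysed. The closest known reaction type is the Lewis acid vinylogous Mukaiyama aldol cyclization of silyl dienol ethers that closes eight-membered carbocycles, followed by the usual hydride reduction of an o-quinone methide. One ring is closed, the nine-membered carbocycle, in a 9-(enolexo)-exo-trig mode at high dilution; the pyran is left for step 7. C4 and C5 are both set as the C4–C5 bond forms: a compact, [4+2]-like synclinal transition state with the ketone oxygen over C2' and the tether exo to the (E)-dienol ether should place C3 and C6 trans across the new bond, and the trans-fused gem-dimethylcyclobutane together with the C8 methylidene should fold the seven-atom tether as in (−)-β-caryophyllene, exposing the ketone and alkene faces that give 4R,5S. The step needs γ- over α-attack (secured by the fully substituted C3' and the eleven-membered ring that α-attack would require), attack by C5 and not by the far less nucleophilic C8 methylidene, and hydride capture of 15 before its C5 proton is lost (secured by the base-free medium and the cold quench).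

Step 7
Reactants: 17 hydroxy triketone
Product: 19 CNP0591516.2 (target), via cyclic hemiketal 18 (not isolated)
Conditions: PPTS (10 mol %), toluene, 4 Å molecular sieves, 60 °C
Reagents that add atoms: none
Why: Acid-catalysed cyclodehydration of a δ-hydroxy β-diketone: the tertiary C4 hydroxyl adds 6-exo-trig to the C2' carbonyl, which is the free one because the C4' enol is locked in its hydrogen bond to the acyl group, and hemiketal 18 loses water to the vinylogous ester, so the C4–O bond and both new stereocenters are retained.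

Compound list
1 | (−)-β-caryophyllene, (1R,4E,9S)-4,11,11-trimethyl-8-methylidenebicyclo[7.2.0]undec-4-ene | C/C1=C\CCC(=C)[C@H]2CC(C)(C)[C@@H]2CC1 | starting material
2 | secondary ozonide of 1 (1,2,4-trioxolane spanning C4 and C5, methylidene intact) | CC13OOC(O3)CCC(=C)[C@H]2CC(C)(C)[C@@H]2CC1 | intermediate
3 | 4-[(1S,2R)-3,3-dimethyl-2-(3-oxobutyl)cyclobutyl]pent-4-enal (C4 methyl ketone, C5 aldehyde) | O=CCCC(=C)[C@H]1CC(C)(C)[C@@H]1CCC(C)=O | intermediate
4 | phloroglucinol (benzene-1,3,5-triol) | Oc1cc(O)cc(O)c1 | starting material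
5 | (S)-2-methylbutanoyl chloride | CC[C@H](C)C(Cl)=O | starting material
6 | (S)-2-methyl-1-(2,4,6-trihydroxyphenyl)butan-1-one | CC[C@H](C)C(=O)c1c(O)cc(O)cc1O | intermediate
7 | (S)-2-methyl-1-(2,4,6-trihydroxy-3-methylphenyl)butan-1-one | CC[C@H](C)C(=O)c1c(O)cc(O)c(C)c1O | intermediate
8 | 3,5-dihydroxy-6,6-dimethyl-2-[(2S)-2-methylbutanoyl]cyclohexa-2,4-dien-1-one | CC[C@H](C)C(=O)C1=C(O)C=C(O)C(C)(C)C1=O | intermediate
9 | 5-hydroxy-2,2-dimethyl-6-methylidene-4-[(2S)-2-methylbutanoyl]cyclohex-4-ene-1,3-dione (o-quinone methide) | CC[C@H](C)C(=O)C1=C(O)C(=C)C(=O)C(C)(C)C1=O | intermediate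
10 | inner salt of 8 bearing a (triphenylphosphonio)methyl group on C3' (enolate / phosphonium zwitterion) | CC[C@H](C)C(=O)C1=C(O)C(C[P+](c2ccccc2)(c2ccccc2)c2ccccc2)=C([O-])C(C)(C)C1=O | intermediate
11 | dilithium bis-enolate of the triphenylphosphorane ylide derived from 10 | CC[C@H](C)C(=O)C1=C([O-])C(C=P(c2ccccc2)(c2ccccc2)c2ccccc2)=C([O-])C(C)(C)C1=O.[Li+].[Li+] | intermediate
12 | (Z)-isomer of 13 at the C5=C7' alkene | CC[C@H](C)C(=O)C1=C(O)C(/C=C\CCC(=C)[C@H]2CC(C)(C)[C@@H]2CCC(C)=O)=C(O)C(C)(C)C1=O | intermediate
13 | 4-[(1E)-5-[(1S,2R)-3,3-dimethyl-2-(3-oxobutyl)cyclobutyl]hexa-1,5-dien-1-yl]-3,5-dihydroxy-6,6-dimethyl-2-[(2S)-2-methylbutanoyl]cyclohexa-2,4-dien-1-one | CC[C@H](C)C(=O)C1=C(O)C(/C=C/CCC(=C)[C@H]2CC(C)(C)[C@@H]2CCC(C)=O)=C(O)C(C)(C)C1=O | intermediate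
14 | bis(trimethylsilyl) ether of 13 at the C2' and C4' enol oxygens (silyl dienol ether) | CC[C@H](C)C(=O)C1=C(O[Si](C)(C)C)C(/C=C/CCC(=C)[C@H]2CC(C)(C)[C@@H]2CCC(C)=O)=C(O[Si](C)(C)C)C(C)(C)C1=O | intermediate
15 | cyclized alkylidene triketone: nine-membered ring closed at C4–C5, C4–OSiMe3, C3'=C7' exocyclic alkene, C2' ketone, C4'–OSiMe3 | C=C1CC[C@@H](C=C3C(=O)C(C)(C)C(=O)C(C(=O)[C@@H](C)CC)=C3O[Si](C)(C)C)[C@@](O[Si](C)(C)C)(C)CC[C@@H]2[C@@H]1CC2(C)C | intermediate
16 | 1,4-hydrosilylation product of 15: C7' methylene, C2'–OSiEt3 enol ether, C4–OSiMe3, C4'–OSiMe3 | C=C1CC[C@@H](CC3=C(O[Si](CC)(CC)CC)C(C)(C)C(=O)C(C(=O)[C@@H](C)CC)=C3O[Si](C)(C)C)[C@@](O[Si](C)(C)C)(C)CC[C@@H]2[C@@H]1CC2(C)C | intermediate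
17 | 3,5-dihydroxy-4-{[(1R,4R,5S,9S)-4-hydroxy-4,11,11-trimethyl-8-methylidenebicyclo[7.2.0]undecan-5-yl]methyl}-6,6-dimethyl-2-[(2S)-2-methylbutanoyl]cyclohexa-2,4-dien-1-one | C=C1CC[C@@H](CC3=C(O)C(C)(C)C(=O)C(C(=O)[C@@H](C)CC)=C3O)[C@@](O)(C)CC[C@@H]2[C@@H]1CC2(C)C | intermediate
18 | cyclic hemiketal of 17 (C4 oxygen bonded to C2', which also carries OH; C3' sp3) | C=C1CC[C@H]2CC3C(O)(O[C@]2(C)CC[C@@H]2[C@@H]1CC2(C)C)C(C)(C)C(=O)C(C(=O)[C@@H](C)CC)=C3O | intermediate
19 | CNP0591516.2: pyran closed between the C4 oxygen and C2' of 17; (1R,4R,5S,9S)-caryophyllane unit, (2S)-2-methylbutanoyl group | C=C1CC[C@H]2CC3=C(O[C@]2(C)CC[C@@H]2[C@@H]1CC2(C)C)C(C)(C)C(=O)C(C(=O)[C@@H](C)CC)=C3O | target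

Total step count: 7
Longest linear sequence: 6 steps (4 → 6 → 8 → 10 → 13 → 17 → 19; the terpene branch 1 → 3 joins at step 5)

Steps most likely to fail

Step 6. The closure of a nine-membered ring onto an unactivated ketone may be outrun by intermolecular aldol addition or by carbonyl-ene attack of the C8 methylidene on the activated ketone. The alkylidene intermediate may lose its C5 proton before hydride arrives, and the facial selectivity at the ketone may be low. The fallback replaces the polar closure by a radical one. It sets out from 13: silylation with tBuMe2SiOTf and 2,6-lutidine should give the bis(tert-butyldimethylsilyl) dienol ether F1. SmI2 with HMPA and t-BuOH in THF at high dilution should then generate the C4 ketyl, which adds to C5 of the conjugated alkene (ketyl–olefin cyclization, again forming C4–C5). After reduction and protonation at C7' this gives the silylated tertiary alcohol F2. TsOH·H2O in toluene at 60 °C should remove the silyl groups and close the pyran, so the fallback comes back to the route at 19.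

Step 5. Ylide formation from the polyanionic zwitterion may be incomplete, the basic ylide may enolize 3, and control of alkene geometry may be poor. The fallback builds the same compound by condensation instead of olefination, setting out from 3 and 8. Wittig homologation of 3 with Ph3P=CHOMe (from the phosphonium chloride and KOtBu, THF, −78 °C) should give the enol ether F3, and aq. HCl in THF the one-carbon-longer keto aldehyde F4. Knoevenagel condensation of F4 with 8 (ethylenediammonium diacetate cat., CH2Cl2) should give the alkylidene triketone F5. The amine then equilibrates F5 by γ-deprotonation to the conjugated (E)-dienol, so the fallback comes back at 13.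

Step 7. The tertiary C4 alcohol may ionize under acid (loss of water to alkenes, or closure through a cation with scrambling of C4), and closure may occur at the C4' instead of the C2' oxygen. The fallback avoids acid and sets out from 17. O-Sulfonylation of the free C2' enol with TsCl and Et3N (CH2Cl2, 0 °C) should give the vinylogous tosylate F6. KN(SiMe3)2 (2 equiv, THF, −78 → 0 °C; aq. NH4Cl) should then close the pyran by intramolecular addition–elimination of the C4 alkoxide at C2', so the fallback comes back at 19.

Further compounds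
F1 | step 6 | bis(tert-butyldimethylsilyl) ether of 13 at the C2' and C4' enol oxygens | CC[C@H](C)C(=O)C1=C(O[Si](C)(C)C(C)(C)C)C(/C=C/CCC(=C)[C@H]2CC(C)(C)[C@@H]2CCC(C)=O)=C(O[Si](C)(C)C(C)(C)C)C(C)(C)C1=O
F2 | step 6 | bis(tert-butyldimethylsilyl) ether of 17 at the C2' and C4' enol oxygens (free tertiary C4 alcohol) | C=C1CC[C@@H](CC3=C(O[Si](C)(C)C(C)(C)C)C(C)(C)C(=O)C(C(=O)[C@@H](C)CC)=C3O[Si](C)(C)C(C)(C)C)[C@@](O)(C)CC[C@@H]2[C@@H]1CC2(C)C
F3 | step 5 | methyl enol ether from homologation of 3 (E/Z mixture), 4-[(1R,2S)-2-(6-methoxy-1-methylidenehex-5-en-1-yl)-3,3-dimethylcyclobutyl]butan-2-one | COC=CCCC(=C)[C@H]1CC(C)(C)[C@@H]1CCC(C)=O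
F4 | step 5 | 5-[(1S,2R)-3,3-dimethyl-2-(3-oxobutyl)cyclobutyl]hex-5-enal | O=CCCCC(=C)[C@H]1CC(C)(C)[C@@H]1CCC(C)=O
F5 | step 5 | alkylidene triketone tautomer of 13 (C3'=C7' exocyclic alkene, C5 methylene) | CC[C@H](C)C(=O)C1=C(O)C(=CCCCC(=C)[C@H]2CC(C)(C)[C@@H]2CCC(C)=O)C(=O)C(C)(C)C1=O
F6 | step 7 | C2' enol 4-methylbenzenesulfonate of 17 | C=C1CC[C@@H](CC3=C(OS(=O)(=O)c4ccc(C)cc4)C(C)(C)C(=O)C(C(=O)[C@@H](C)CC)=C3O)[C@@](O)(C)CC[C@@H]2[C@@H]1CC2(C)C
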